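## The problem

1. Numbering used throughout:
   - Ring A is the trione C1(benzoyl)–C2(=O)–C3–C4(=O)–C5(geranyl)–C9(=O).
   - Ring B is C1–C9–C5–C6H2–C7H–C8Me2.
   - C10H2–C11H ties C7 to C3 and closes the two seven-membered rings C and D of the homoadamantane.
   - Ring E is the cyclopentane C3–C11–C12Me2–C13H(isopropenyl)–C14H2.
   - The "cap face" is the face of ring A from which C1→C2→C3→C4→C5→C9 runs clockwise.
2. Ring A is the nucleus of a phlorobenzophenone whose three nucleophilic carbons have all become quaternary. C5–C6, C1–C8 and C3–C11 all leave from the cap face, so C1, C3, C5 and C7 form one stereochemical unit. C11 and C13 are independent of it.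
3. The hardest bond is C1–C8. It joins two quaternary carbons, and C1 (triacyl) is the least nucleophilic carbon of ring A.
4. The chain on C7 must point endo, over ring A. This is the less stable orientation, and every annulation or intermolecular trapping at C7 avoids it.
5. C5 carries geranyl and C3 a prenyl-derived chain. No alkylation of the flat arene can tell these two carbons apart, so the two groups must arrive by different reaction types.
6. The geranyl alkenes and the isopropenyl group exclude strong acid. The non-enolisable 1,3-diketones around C1, C3 and C5 exclude hard nucleophiles late in the route.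
7. The feature that opens the key step is that C7 is the only hydrogen-bearing neighbour of C8. Written as C=O, it makes C9(=O)–C1–C8–C7(=O) a 1,4-diketone whose central bond joins the α-carbons of two enol derivatives. Ring B can therefore be closed by oxidative (anodic) coupling on a dearomatised benzophenone.
8. C3–C11 likewise joins two carbons that are both nucleophilic. The same oxidative logic therefore stitches the rest of the cap.

## Retrosynthesis

**18 ⇒ 17.** C3–C11 and C12–C13 are cut, which opens rings C, D and E.
- C3 is an enol carbon and C11 is the nucleophilic end of a prenyl alkene, so only an oxidative radical union fits.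
- Polar cuts at C11 would need SN2 displacement at a neopentyl secondary carbon.
- 17 has two rings and three stereocentres fewer than 18.
- The forward step must keep the C3 radical away from the geranyl group and must set C11 and C13.

**17 ⇒ 16 ⇒ 13 (+14) ⇒ 12.** C10–C11 is cut as an sp3–sp2 coupling, and C7–H is traced to an exocyclic alkene and then to a C7 ketone.
- Any carbon delivered to C7 from outside would end up exo.
- Delivering hydrogen from the open exo face of 13 pushes C10 endo.
- 12 has no C7 stereocentre.
- The forward steps need one chemoselective methylenation and one hydroboration of a 1,1-disubstituted alkene beside three trisubstituted ones.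

**12 ⇒ 10 + 11.** C3–C14 is cut as a vinyl bromide coupling.
- The bromine has a second duty: on the arene it blocks C3 and makes it a poor nucleophile, so C5 alone is alkylated.
- Placing prenyl on C3 from the start would make C3 and C5 indistinguishable. It would also offer the C1 radical a second alkene.

**10 ⇒ 9 (key).** C1–C8 is cut as the central bond of the 1,4-diketone C9/C7.
- The neighbouring cut C5–C6 is easy and is kept for the fragment union.
- A cationic C8 would need acid and would prefer oxygen or C3.
- 9 is monocyclic with a single stereocentre. 10 has ring B, both bridgeheads and the adjacent quaternary pair.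
- The forward step must oxidise the C1 enolate and join it to C8 in the 6-endo mode, ahead of the geranyl alkene.

**9 ⇒ 8 + 4.** C5–C6 is cut as an alkylative dearomatisation.
- This is the only step that creates absolute configuration.
- 8 is flat and achiral, and 4 is a five-carbon allylic bromide.
- The forward step asks for C-alkylation at the one alkyl-bearing ring carbon and for facial control by a chiral ion pair.

**8 ⇒ 5 + 7 through 6, and 4 ⇒ 1 through 2 and 3.**
- Bromination and then geranylation of the symmetric benzophenone 5 each meet only one possible site.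
- 4 comes from the α-keto ester 1. Its single α-hydrogen fixes the position of the enol ether double bond (future C7=C8).

## Roads not taken

**Alternative 1:** the biogenetic and most obvious cut, C1–C8 as tertiary cation plus enol with C7 preset.
- Forward key step: acid would protonate the isopropenyl group of monocyclic A1 (C5: geranyl and a lavandulyl-type chain; C3: prenyl). C1 would trap the C8 cation to give 17, which is then closed as in step 12.
- A1 cannot be assembled with control. Alkylation of a 3-geranyl-5-prenyl arene cannot choose between C3 and C5.
- C5 would form without relation to C7, and only one diastereomer can give the endo chain.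
- The acid meets five alkenes of similar basicity.
- The cation prefers oxygen or the more nucleophilic C3. For the needed diastereomer, attack at C3 is also the favoured exo chair.
- The chosen plan removes all four problems with the bromine block, the achiral arm, the non-acidic oxidation and the methylated O4.

**Alternative 2:** ring A cut from ring B at C1–C2 and C4–C5.
- Forward key step: Effenberger-type annulation of the enol ether of ketone A2 with malonyl dichloride.
- The three-carbon bridge forms on the face of A2 away from the C7 chain. This gives the exo epimer A3, whose prenyl group cannot reach C3, so the cage cannot be closed.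
- Geranyl, benzoyl and prenyl would then each need a separate strong-base metalation.
- O-methylation of the unsymmetrical diketone would give regioisomers.

**Alternative 3:** C1–C8 cut as opening of a tertiary epoxide by an enol ether on a reduced ring A.
- Forward key step: Lewis acid cyclisation of diene A4, made by double alkylation of 1,5-dimethoxycyclohexa-1,4-diene.
- Regiocontrol at C5 and absolute control from the epoxide are excellent.
- However, ring A arrives with C2 as CH2 and with C1 and C3 bare, and C7 carries an exo oxygen.
- That oxygen must still be taken to the same ketone pivot as 12. At least six more steps (allylic oxidation, ketal opening, alcohol oxidation, two metalations) are therefore needed to reach the level of 12.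

Key step: step 7

Assumption: cotoin (5) is taken as purchased; in step 6 whichever pseudo-enantiomer of the cinchona salt delivers the drawn configuration at C5 is used.

## Steps

Step 1
Reactants: 1 methyl 3-methyl-2-oxobutanoate
Product: 2 methyl 2-[(tert-butyldimethylsilyl)oxy]-3-methylbut-2-enoate
Conditions: TBSOTf, Et3N, CH2Cl2, 0 °C to rt
Reagents that add atoms: tert-butyldimethylsilyl triflate, CC(C)(C)[Si](C)(C)OS(=O)(=O)C(F)(F)F
Why: Soft enolisation and O-silylation of an α-keto ester; the isopropyl methine is the only α-hydrogen, so the tetrasubstituted silyl enol ether (future C7=C8) forms as one regioisomer with no E/Z question.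

Step 2
Reactants: 2 methyl 2-[(tert-butyldimethylsilyl)oxy]-3-methylbut-2-enoate
Product: 3 2-[(tert-butyldimethylsilyl)oxy]-3-methylbut-2-en-1-ol
Conditions: DIBAL-H (2.2 equiv), CH2Cl2, −78 °C; aq. Rochelle salt
Reagents that add atoms: none
Why: 1,2-Reduction of a conjugated ester to the allylic alcohol; low temperature and a neutral work-up should keep the silyl enol ether and suppress oxygen-to-oxygen silyl shift.

Step 3
Reactants: 3 2-[(tert-butyldimethylsilyl)oxy]-3-methylbut-2-en-1-ol
Product: 4 1-bromo-2-[(tert-butyldimethylsilyl)oxy]-3-methylbut-2-ene
Conditions: CBr4, PPh3, 2,6-lutidine, CH2Cl2, −20 °C; used without storage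
Reagents that add atoms: carbon tetrabromide, BrC(Br)(Br)Br
Why: Appel bromination of a primary allylic alcohol under buffered conditions; 2-silyloxyallyl halides are isolable reagents.

Step 4
Reactants: 5 cotoin, (2,6-dihydroxy-4-methoxyphenyl)(phenyl)methanone
Product: 6 (3-bromo-2,6-dihydroxy-4-methoxyphenyl)(phenyl)methanone
Conditions: NBS (1.0 equiv), CH2Cl2/MeCN, −40 to 0 °C
Reagents that add atoms: N-bromosuccinimide, O=C1CCC(=O)N1Br
Why: Electrophilic aromatic bromination; the two free ring positions of 5 are equivalent, so one equivalent of NBS should give a single monobromide (future C3–Br).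

Step 5
Reactants: 6 (3-bromo-2,6-dihydroxy-4-methoxyphenyl)(phenyl)methanone; 7 geranyl bromide
Product: 8 {3-bromo-5-[(2E)-3,7-dimethylocta-2,6-dienyl]-2,6-dihydroxy-4-methoxyphenyl}(phenyl)methanone
Conditions: KOH, MeOH/H2O, 0 °C
Reagents that add atoms: none
Why: Base-mediated C-alkylation of an acylphloroglucinol ether with an allylic bromide in protic medium; only one ring C–H is left, and SN2 displacement keeps the E alkene.

Step 6
Reactants: 8 {3-bromo-5-[(2E)-3,7-dimethylocta-2,6-dienyl]-2,6-dihydroxy-4-methoxyphenyl}(phenyl)methanone; 4 1-bromo-2-[(tert-butyldimethylsilyl)oxy]-3-methylbut-2-ene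
Product: 9 2-benzoyl-6-bromo-4-geranyl-3-hydroxy-5-methoxy-4-{2-[(tert-butyldimethylsilyl)oxy]-3-methylbut-2-enyl}cyclohexa-2,5-dien-1-one (C5 quaternary: C6 arm on the cap face, geranyl on the other face)
Conditions: N-(9-anthracenylmethyl)-O-allylcinchoninium or -cinchonidinium bromide (10 mol %; pseudo-enantiomer chosen for the configuration of 9), CsOH·H2O, toluene/CH2Cl2, 4 Å molecular sieves, −50 °C; pH 6 buffer
Reagents that add atoms: none
Why: Asymmetric phase-transfer alkylative dearomatisation; acylphloroglucinols are known to be C-alkylated at an alkyl-bearing carbon, and chiral cinchona ion pairs are known to make such dearomatisations enantioselective. C5 is the only donor-substituted ring carbon (C1 is acylated, C3 brominated), both OH groups are chelated to the benzoyl group, and the electrophile is a soft allylic bromide. The ion pair sets C5, the only source of absolute configuration in the route.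

Step 7
Reactants: 9 the dienone of step 6
Product: 10 1-benzoyl-3-bromo-5-geranyl-4-methoxy-8,8-dimethylbicyclo[3.3.1]non-3-ene-2,7,9-trione (C6 and C8 on the cap face of ring A; benzoyl and geranyl pointing outward)
Conditions: undivided cell, reticulated vitreous carbon anode, Pt cathode, constant current (2.1 F/mol), Et4NOTs (0.1 M), 2,6-lutidine, MeOH/CH2Cl2 (1:4), 0 °C
Reagents that add atoms: none
Why: Proposed new method: 2,6-lutidine turns the acidic 2-benzoyl-1,3-dione unit (C9–C1–C2) of 9 into its enolate, the most easily oxidised group present, and loss of one electron at the anode gives the C1 triacylmethyl radical, which cannot spread to C3 because O4 is methylated and C3 carries bromine. This electrophilic radical adds to C8, the nucleophilic carbon of the tetrasubstituted silyl enol ether, and the α-silyloxy radical left at C7 is oxidised at once to a silyloxocarbenium ion that methanol desilylates to the C7 ketone (if the enol ether is oxidised first, attack of the enolate carbon C1 on its radical cation makes the same bond). The closest known reaction types are the anodic, Mn(OAc)3- and (NH4)2Ce(NO3)6-mediated additions of 1,3-dicarbonyl radicals to enol ethers and silyl enol ethers (1,4-dicarbonyl synthesis) and the intramolecular anodic coupling of enol ethers, which builds quaternary carbons; new here are the triacyl radical, the bridged ring and the two adjacent quaternary carbons, for which the early transition state of a radical addition is the best available answer. Ring B closes in the 6-endo-trig mode, because the 5-exo mode would bond C1 to the fully substituted, oxygen-bearing C7 against polarity and against the endo preference of radicals that hold a carbonyl group (C9) inside the forming ring. The one new stereocentre, C1, is set by C5, since the one-carbon tether C6 lets C8 reach C1 only on the face of ring A on which C6 stands. The step needs selectivity for the enol ether over the 2',3'-alkene of the geranyl group (5-exo attack from the other face), which the far higher nucleophilicity and lower oxidation potential of the enol ether should secure, and it avoids O-alkylation because the bond is made by addition of a carbon radical.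

Step 8
Reactants: 10 the bromo trione of step 7; 11 tributyl(3-methylbut-2-enyl)stannane
Product: 12 1-benzoyl-5-geranyl-4-methoxy-8,8-dimethyl-3-(3-methylbut-2-enyl)bicyclo[3.3.1]non-3-ene-2,7,9-trione (C1, C5 as in 10)
Conditions: Pd2(dba)3 (5 mol %), AsPh3, DMF, 60 °C
Reagents that add atoms: none
Why: Stille coupling of an α-bromo enone with a prenylstannane, a standard way to place a linear prenyl group on an sp2 carbon; neutral conditions spare the ketones and the non-enolisable diketone at C1.

Step 9
Reactants: 12 the 3-prenyl trione of step 8
Product: 13 1-benzoyl-5-geranyl-4-methoxy-8,8-dimethyl-7-methylidene-3-(3-methylbut-2-enyl)bicyclo[3.3.1]non-3-ene-2,9-dione (C1, C5 as in 10)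
Conditions: Cp2TiMe2 (1.5 equiv), toluene, 70 °C, dark
Reagents that add atoms: dimethyltitanocene, [CH3-].[CH3-].[Ti+4].c1cc[cH-]c1.c1cc[cH-]c1
Why: Petasis methylenation, which is non-basic and suited to hindered enolisable ketones. C7 is the only carbonyl with a CH2 neighbour: C9 lies between two quaternary carbons, the benzoyl group sits on quaternary C1, and C2 is a vinylogous ester.

Step 10
Reactants: 13 the 7-methylidene dione of step 9; 14 1-bromo-2-methylprop-1-ene
Product: 16 1-benzoyl-5-geranyl-4-methoxy-8,8-dimethyl-3,7-bis(3-methylbut-2-enyl)bicyclo[3.3.1]non-3-ene-2,9-dione (H-7 exo, C10 endo over ring A; C1, C5 as in 10), via B-alkyl-9-BBN adduct 15 (not isolated)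
Conditions: 9-BBN-H, THF, 0 °C to rt; then 14, Pd(dppf)Cl2 (5 mol %), AsPh3, Cs2CO3, DMF/THF/H2O, rt
Reagents that add atoms: 9-borabicyclo[3.3.1]nonane, [H]B1C2CCCC1CCC2 (its atoms stay only in 15)
Why: Hydroboration followed by B-alkyl Suzuki–Miyaura coupling; 9-BBN-H takes 1,1-disubstituted alkenes well ahead of trisubstituted ones. The endo face of C7=C10 is closed by ring A and the C3 prenyl group, so hydrogen is delivered to C7 from the exo face and C10 is turned endo.

Step 11
Reactants: 16 the methyl enol ether of step 10
Product: 17 1-benzoyl-5-geranyl-4-hydroxy-8,8-dimethyl-3,7-bis(3-methylbut-2-enyl)bicyclo[3.3.1]non-3-ene-2,9-dione (enol form; stereocentres as in 16)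
Conditions: LiCl, DMSO, 120 °C; dilute aq. HCl
Reagents that add atoms: none
Why: Krapcho-type SN2 demethylation of a vinylogous methyl ester by chloride, the usual last unmasking in this compound class; no stereocentre is touched.

Step 12
Reactants: 17 the enol of step 11
Product: 18 the target (C11 bonded to C3 on the cap face; C12 on the C4 side of C11; isopropenyl on C13 trans to C10 and cis to H-11)
Conditions: Mn(OAc)3·2H2O (2.2 equiv), Cu(OAc)2·H2O (0.5 equiv), degassed AcOH, 25–40 °C
Reagents that add atoms: none
Why: Oxidative free-radical cyclisation with trivalent manganese: the C3 radical can reach only the endo prenyl group (the bridgehead geranyl points away), adds to C11, the C12 radical closes 5-exo on C13, and divalent copper oxidises the last tertiary radical to the less substituted alkene. C3 is fixed by the cage, and at C11 the CMe2 end should turn to the C4/C6H2 side, away from the C8 methyls and the benzoyl group. A chair-like 5-exo transition state places the new side chain on C13 trans to C10.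

## Compound list

1 | methyl 3-methyl-2-oxobutanoate | COC(=O)C(=O)C(C)C | starting material
2 | methyl 2-[(tert-butyldimethylsilyl)oxy]-3-methylbut-2-enoate | COC(=O)C(O[Si](C)(C)C(C)(C)C)=C(C)C | intermediate
3 | 2-[(tert-butyldimethylsilyl)oxy]-3-methylbut-2-en-1-ol | OCC(O[Si](C)(C)C(C)(C)C)=C(C)C | intermediate
4 | 1-bromo-2-[(tert-butyldimethylsilyl)oxy]-3-methylbut-2-ene | BrCC(O[Si](C)(C)C(C)(C)C)=C(C)C | intermediate
5 | cotoin, (2,6-dihydroxy-4-methoxyphenyl)(phenyl)methanone | COc1cc(O)c(C(=O)c2ccccc2)c(O)c1 | starting material
6 | (3-bromo-2,6-dihydroxy-4-methoxyphenyl)(phenyl)methanone | COc1cc(O)c(C(=O)c2ccccc2)c(O)c1Br | intermediate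
7 | geranyl bromide | BrC/C=C(\C)CCC=C(C)C | starting material
8 | (3-bromo-5-geranyl-2,6-dihydroxy-4-methoxyphenyl)(phenyl)methanone | COc1c(Br)c(O)c(C(=O)c2ccccc2)c(O)c1C/C=C(\C)CCC=C(C)C | intermediate
9 | dearomatised dienone, C5 bearing geranyl and the silyloxyallyl arm | BrC1=C(OC)[C@@](C/C=C(\C)CCC=C(C)C)(CC(O[Si](C)(C)C(C)(C)C)=C(C)C)C(O)=C(C(=O)c2ccccc2)C1=O | intermediate
10 | 1-benzoyl-3-bromo-5-geranyl-4-methoxy-8,8-dimethylbicyclo[3.3.1]non-3-ene-2,7,9-trione | BrC1=C(OC)[C@@]2(C/C=C(\C)CCC=C(C)C)CC(=O)C(C)(C)[C@](C(=O)c3ccccc3)(C2=O)C1=O | intermediate
11 | tributyl(3-methylbut-2-enyl)stannane | CCCC[Sn](CCCC)(CCCC)CC=C(C)C | starting material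
12 | 3-prenyl 2,7,9-trione | CC(C)=CCC1=C(OC)[C@@]2(C/C=C(\C)CCC=C(C)C)CC(=O)C(C)(C)[C@](C(=O)c3ccccc3)(C2=O)C1=O | intermediate
13 | 7-methylidene 2,9-dione | CC(C)=CCC1=C(OC)[C@@]2(C/C=C(\C)CCC=C(C)C)CC(=C)C(C)(C)[C@](C(=O)c3ccccc3)(C2=O)C1=O | intermediate
14 | 1-bromo-2-methylprop-1-ene | CC(C)=CBr | starting material
15 | endo C10 B-alkyl-9-BBN adduct | CC(C)=CCC1=C(OC)[C@@]2(C/C=C(\C)CCC=C(C)C)C[C@@H](CB3C4CCCC3CCC4)C(C)(C)[C@](C(=O)c3ccccc3)(C2=O)C1=O | intermediate
16 | 7-endo-prenyl methyl enol ether | CC(C)=CCC1=C(OC)[C@@]2(C/C=C(\C)CCC=C(C)C)C[C@@H](CC=C(C)C)C(C)(C)[C@](C(=O)c3ccccc3)(C2=O)C1=O | intermediate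
17 | 7-endo-prenyl enol (free 1,3-diketone) | CC(C)=CCC1=C(O)[C@@]2(C/C=C(\C)CCC=C(C)C)C[C@@H](CC=C(C)C)C(C)(C)[C@](C(=O)c3ccccc3)(C2=O)C1=O | intermediate
18 | CNP0110731.1 | C=C(C)[C@@H]1C[C@@]23C(=O)[C@@]4(C/C=C(\C)CCC=C(C)C)C[C@@H](C[C@H]2C1(C)C)C(C)(C)[C@](C(=O)c1ccccc1)(C4=O)C3=O | target

## Step count and risks

Total step count: 12. Longest linear sequence: 10 (steps 1–3, then 6–12). The arene branch (steps 4–5, then 6–12) has 9.

**Step 7 (key step).**
- What may go wrong: the C1 radical is strongly stabilised and crowded, so its addition to the disubstituted end of the enol ether may be slow or reversible. In that case 5-exo attack on the geranyl alkene, radical dimerisation or simple loss of the silyl group could take over.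
- Fallback, polar and in two known operations, from 9 back to 10: NBS (THF, −78 °C) brominates the silyl enol ether of 9 at C8 to give the tertiary α-bromo ketone F1. Na2CO3 in 2,2,2-trifluoroethanol then ionises F1 through its C6 enol to the oxyallyl cation, and the C1 enolate captures it at C8, the only terminus it can reach in a six-membered ring, to give 10.

**Step 6.**
- What may go wrong: the ion pair may discriminate poorly between the faces of the flat phenoxide, and O-alkylation may compete.
- Fallback, from 3 and 8 back to 9: 3 is converted with methyl chloroformate and pyridine into the allylic methyl carbonate F2. It is joined to 8 by an asymmetric Tsuji–Trost allylation with Pd2(dba)3·CHCl3 and N,N'-(trans-cyclohexane-1,2-diyl)bis[2-(diphenylphosphino)benzamide] (enantiomer as required for 9) in CH2Cl2. The π-allyl complex of divalent palladium is attacked at its CH2 end, and the ligand pocket selects the face of C5.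

**Step 10.**
- What may go wrong: hydroboration next to quaternary C8 may be slow enough for reduction of the C9 or benzoyl carbonyl by the borane to compete, and some endo-face attack is possible.
- Fallback, from 12 back to 16, makes the carbon bond first and inverts the outcome by hydrogen transfer:
  1. Prenylbarium chloride (α-selective, THF, −78 °C) adds to the C7 ketone from the exo face to give the tertiary alcohol F3.
  2. Methyl chlorooxoacetate and DMAP give the methyl oxalate F4.
  3. Bu3SnH/AIBN (Barton–McCombie-type deoxygenation) generates the tertiary C7 radical, which takes hydrogen on the open exo face and leaves the prenyl group endo, to give 16.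

**Step 12.**
- What may go wrong: the prenyl alkene may present the wrong face at C11. The C12 radical may be oxidised or may abstract hydrogen before it closes. The closure at C13 may be unselective.
- Fallback, from 17 back to 18, separates initiation from termination:
  1. NCS chlorinates C3 on the outer face to give the 3-chloro diketone F5.
  2. CuCl with tris(2-pyridylmethyl)amine (monovalent copper, DCE, 60 °C) runs the same two closures as an atom-transfer radical cyclisation, ending in the tertiary chloride F6.
  3. AgOTf and 2,6-lutidine eliminate HCl toward the methyl group to give 18.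

**Step 8.**
- What may go wrong: allyl transposition during transfer from tin could place a 1,1-dimethylallyl group on C3, and protodebromination may compete.
- Fallback, from 10 back to 12: Stille coupling with allyltributylstannane, which has no regiochemical choice, gives the 3-allyl trione F7. Cross metathesis with 2-methylbut-2-ene (second-generation Hoveyda–Grubbs catalyst, CH2Cl2, 40 °C) then turns the allyl group into prenyl, while the trisubstituted geranyl alkenes stay inert.

## Further compounds

F1 | step 7 | C8 tertiary α-bromo ketone of the dearomatised dienone | BrC1=C(OC)[C@@](C/C=C(\C)CCC=C(C)C)(CC(=O)C(C)(C)Br)C(O)=C(C(=O)c2ccccc2)C1=O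
F2 | step 6 | 2-[(tert-butyldimethylsilyl)oxy]-3-methylbut-2-enyl methyl carbonate | COC(=O)OCC(O[Si](C)(C)C(C)(C)C)=C(C)C
F3 | step 10 | 7-endo-hydroxy-7-exo-prenyl adduct of 12 | CC(C)=CCC1=C(OC)[C@@]2(C/C=C(\C)CCC=C(C)C)C[C@](O)(CC=C(C)C)C(C)(C)[C@](C(=O)c3ccccc3)(C2=O)C1=O
F4 | step 10 | methyl oxalate of F3 | CC(C)=CCC1=C(OC)[C@@]2(C/C=C(\C)CCC=C(C)C)C[C@](OC(=O)C(=O)OC)(CC=C(C)C)C(C)(C)[C@](C(=O)c3ccccc3)(C2=O)C1=O
F5 | step 12 | 3-chloro-3-prenyl trione (chlorine on the outer face) | CC(C)=CC[C@@]1(Cl)C(=O)[C@@]2(C/C=C(\C)CCC=C(C)C)C[C@@H](CC=C(C)C)C(C)(C)[C@](C(=O)c3ccccc3)(C2=O)C1=O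
F6 | step 12 | cage with a 2-chloropropan-2-yl group on C13 | CC(C)(Cl)[C@@H]1C[C@@]23C(=O)[C@@]4(C/C=C(\C)CCC=C(C)C)C[C@@H](C[C@H]2C1(C)C)C(C)(C)[C@](C(=O)c1ccccc1)(C4=O)C3=O
F7 | step 8 | 3-allyl 2,7,9-trione | C=CCC1=C(OC)[C@@]2(C/C=C(\C)CCC=C(C)C)CC(=O)C(C)(C)[C@](C(=O)c3ccccc3)(C2=O)C1=O
A1 | alternative 1 | monocyclic dienone with geranyl and a lavandulyl-type chain on C5 and prenyl on C3 | CC(C)=CCC1=C(O)[C@@](C/C=C(\C)CCC=C(C)C)(C[C@@H](CC=C(C)C)C(C)=C)C(O)=C(C(=O)c2ccccc2)C1=O
A2 | alternative 2 | 3,3-dimethyl-4-(3-methylbut-2-enyl)cyclohexanone | O=C1CC[C@H](CC=C(C)C)C(C)(C)C1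
A3 | alternative 2 | 7-exo-prenyl-8,8-dimethylbicyclo[3.3.1]nonane-2,4,9-trione | C1C(=O)[C@H]2C[C@H](CC=C(C)C)C(C)(C)[C@H](C2=O)C1=O
A4 | alternative 3 | 6-geranyl-6-[(3,3-dimethyloxiran-2-yl)methyl]-1,5-dimethoxycyclohexa-1,4-diene | COC1=CCC=C(OC)C1(C/C=C(\C)CCC=C(C)C)C[C@@H]1OC1(C)C
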